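All runs come from a simulation with made-up constants; scatter was added.

- The ratio of over-reaction to making target, read from the runs, is what we carry into the next run, since Wednesday's and Saturday's are both meant to push more substrate through, and we must reckon how much of that push ends as target before choosing between them.

| setting | red | amber | grey | flask |
|---|---|---|---|---|
| substrate | 0.80 M | 1.8 M | 1.2 M | 1.2 M |
| reagent in the second phase | 1.2 equiv | 1.2 equiv | 2.4 equiv | 1.20 equiv |
| remark | run made earlier | run made earlier | run made earlier |  |
| time |  |  |  | 1.5 h |
| volume of the second phase over the first |  |  |  | 1.0 |

| run | time / min | target / % | substrate / % |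
|---|---|---|---|
| red | 6.00 | 0.5 | 100.2 |
| red | 20.0 | 1.7 | 98.1 |
| red | 30.0 | 2.9 | 96.7 |
| red | 50.0 | 6.5 | 92.8 |
| red | 80.0 | 10.6 | 86.4 |
| amber | 15.0 | 2.1 | 97.9 |
| amber | 30.0 | 5.1 | 94.0 |
| amber | 40.0 | 7.8 | 90.8 |
| amber | 60.0 | 11.4 | 86.0 |
| amber | 80.0 | 14.6 | 80.9 |
| grey | 6.00 | 0.4 | 98.8 |
| grey | 20.0 | 4.3 | 95.4 |
| grey | 30.0 | 7.8 | 91.0 |
| grey | 50.0 | 13.7 | 82.3 |
| grey | 80.0 | 18.8 | 70.3 |

(standard deviation of a reading: 0.3 percentage points)

- in the second phase: reagent in the second phase; everything else is in the first
- charges count per volume of the first phase; a concentration in a rate is the amount of a species over the volume of its own phase; every rate counts per litre of the first phase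
- the numbers in the tables scatter by 0.3 percentage points (one standard deviation)
- the earlier runs hold the two phases in the same ratio of volumes as the flask asked about

- the target standing at 1.5 h, as a percentage of the substrate charged
- the change that raises the amount of target at 1.5 h, in percent of the substrate charged most ("none" if none brings more than 2 percentage points) (Wednesday's / Saturday's / none)
- amount of target at 1.5 h, in percent of the substrate charged, after Saturday's

- Wednesday's: doubling the amount of reagent in the second phase, all else as stated
- Saturday's: doubling the transfer coefficient of the reagent in the second phase, all else as stated

- We assume that making target and over-reacting it use the same reagent in the reaction phase, so its level cancels, and target is then the fraction of substrate lost minus a correction, the over-reaction ratio times that fraction squared, over 2.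
- The last grey reading gives 2.47 for this over-reaction ratio, which is 2 times the unrecovered fraction over the squared lost fraction, a reading of the selectivity factor; the amber run, with other charges, reads 2.47.
- The flask's concentration is the geometric mean of red and amber, so we take the geometric mean of their last losses, 16.1%, and extend it at their mean late slope to 18.5%, which the correction turns into 14.2% of target.
- Wednesday's flask is the grey run extended: a loss of 33.7% gives 19.7%.
- For Saturday's, the last loss from red to amber grows as the substrate charge to the power 0.419, which we read as the reaction's share of a series resistance; halving the transfer share gives a loss of 26.0% and 17.7% of target, less than Wednesday's, so we would charge the doubled reagent.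
- The forecast gives 13.7%, 17% after Saturday's and Wednesday's (“Wednesday's is therefore best”), its flask figure lying below ours.
- The flask gives 14.1%, 17.6% after Saturday's, and Wednesday's with a gain of 5.3 percentage points against 3.6 points.

    reagent in the reaction phase ⇌ reagent in the second phase, rate k1*([reagent in the reaction phase] - [reagent in the second phase]/K1) per volume of the first phase (partition coefficient = 2.80, kL = 2.00 × 10⁻⁴ /s)
    substrate + reagent in the reaction phase → target (k = 4.40 × 10⁻⁴ /M/s)
    reagent in the reaction phase + target → over-reacted product (k = 0.00120 /M/s)
    reagent in the reaction phase → decomposed reagent (k = 2.00 × 10⁻⁵ /s)

- Put through the ratio, the flask's lost 18.6% gives 14.3% of target, and the neighbour with 2.0 M of substrate, losing 21.9%, gives 16.0% against its simulated 15.7%. Wednesday's leads in the flask partly through the transfer bottleneck and the over-reaction acting together. The flask run without the over-reaction step holds 20.3% of target against 14.1%.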